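## Retrosynthetic overview

- The target is reached from its O-methyl tetronate, O-silyl ether by removing the tetronate O–CH3 group and then the tertiary O–Si group.
- Key disconnection: the bond C1′–C2′ (ylidene CH to the CH(CH3) stereocentre) and the lactone bond O1–C2 are made in one operation from a potassium sec-alkyltrifluoroborate and a diazo keto ester, by boron-to-carbon shift with N2 extrusion followed by enol-lactonisation.
- Enabling feature: in the butenolide ring (O1, C2=O, C3–CH3, C4–O, C5) the atom C5 is an enol-ester carbon, that is a masked C5 ketone with C1′ as its α-carbon, and C2 sits cis to C5 across C3=C4. A diazo group on C1′ therefore gives both the C1′–C2′ bond and the C5–O enolate that becomes O1.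
- The trifluoroborate comes from (R)-linalool (carbinol stereocentre bought): furylpropyl arm by hydroboration and alkyl–alkyl Suzuki–Miyaura coupling, E-selective allylic oxidation, allyl–vinyl coupling, hydroboration, then C2′ set by (+)-sparteine lithiation–borylation. The diazo keto ester comes from diethyl oxalpropionate through methoxymethylmaleic anhydride.
- Ring order: the furan is bought; the anhydride ring is made in step 3 and opened in step 4 (it fixes the cis geometry at C3=C4); the butenolide ring is made last, in step 13.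

Key step: step 13

Remark: compounds 2 and 3 are carried as mixtures of alkene isomers because anhydride formation in step 3 is expected to converge them; (R)-(−)-linalool of high enantiomeric purity is assumed.

## Route

Step 1
Reactants: 1 diethyl 2-methyl-3-oxobutanedioate (diethyl oxalpropionate)
Product: 2 diethyl 2-methoxy-3-methylbut-2-enedioate (E/Z mixture)
Conditions: Me2SO4, K2CO3, DMF, rt
Reagents that add atoms: dimethyl sulfate, COS(=O)(=O)OC
Why: O-methylation of the potassium enolate of a strongly enolised 1,3-dicarbonyl compound by a hard methylating agent in a dipolar solvent should give the methyl enol ether; its geometry is of no consequence here.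

Step 2
Reactants: 2 diethyl 2-methoxy-3-methylbut-2-enedioate
Product: 3 2-methoxy-3-methylbut-2-enedioic acid (E/Z mixture)
Conditions: KOH, EtOH/H2O, 60 °C; then HCl (aq.) to pH 1
Reagents that add atoms: potassium hydroxide, [K+].[OH-]
Why: Saponification of both ethyl esters should proceed without loss of the β-methoxy enol ether, which is stable to aqueous hydroxide at moderate temperature.

Step 3
Reactants: 3 2-methoxy-3-methylbut-2-enedioic acid
Product: 4 3-methoxy-4-methylfuran-2,5-dione (methoxymethylmaleic anhydride)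
Conditions: Ac2O, 110 °C
Reagents that add atoms: none
Why: Cyclodehydration with acetic anhydride should give the five-membered maleic-type anhydride, and the hot acidic medium should isomerise the donor–acceptor C=C bond so that both alkene isomers of 3 funnel into 4.

Step 4
Reactants: 4 3-methoxy-4-methylfuran-2,5-dione
Product: 6 methyl (2E)-5-diazo-3-methoxy-2-methyl-4-oxopent-2-enoate, via diazo keto acid 5 (not isolated)
Conditions: CH2N2 (3 equiv), Et2O/THF, −10 °C → rt
Reagents that add atoms: diazomethane, C=[N+]=[N-]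
Why: C-Acylation of diazomethane by an anhydride (the first stage of an Arndt–Eistert sequence) should occur at the carbonyl next to the methoxy-bearing carbon, because the other carbonyl is deactivated as a vinylogous carbonate; the released acid 5 is esterified by further diazomethane and the cis arrangement of the two acyl groups is inherited from the ring.

Step 5
Reactants: 7 (R)-(−)-linalool, (3R)-3,7-dimethylocta-1,6-dien-3-ol
Product: 8 tert-butyl{[(3R)-3,7-dimethylocta-1,6-dien-3-yl]oxy}dimethylsilane
Conditions: TBSOTf, 2,6-lutidine, CH2Cl2, 0 °C → rt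
Reagents that add atoms: tert-butyldimethylsilyl trifluoromethanesulfonate, CC(C)(C)[Si](C)(C)OS(=O)(=O)C(F)(F)F
Why: Silylation of a hindered tertiary alcohol with a silyl triflate and a hindered pyridine base is standard and gives an ether that should survive all later steps up to the final fluoride treatment.

Step 6
Reactants: 8 tert-butyl{[(3R)-3,7-dimethylocta-1,6-dien-3-yl]oxy}dimethylsilane; 9 3-(bromomethyl)furan
Product: 11 tert-butyl{[(4S)-1-(furan-3-yl)-4,8-dimethylnon-7-en-4-yl]oxy}dimethylsilane, via B-alkyl-9-BBN adduct 10 (not isolated)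
Conditions: 9-BBN, THF, 0 °C → rt; then 9, Pd(OAc)2 (cat.), PCy3, K3PO4·H2O, THF, rt
Reagents that add atoms: none
Why: Hydroboration with 9-BBN is selective for the monosubstituted vinyl group over the trisubstituted alkene, and the B-alkyl-9-BBN adduct should then undergo alkyl–alkyl Suzuki–Miyaura coupling with the benzylic-type bromide under Pd/PCy3 catalysis; the carbinol stereocentre is not touched.

Step 7
Reactants: 11 tert-butyl{[(4S)-1-(furan-3-yl)-4,8-dimethylnon-7-en-4-yl]oxy}dimethylsilane
Product: 12 (2E,6S)-6-[(tert-butyldimethylsilyl)oxy]-9-(furan-3-yl)-2,6-dimethylnon-2-en-1-ol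
Conditions: SeO2 (cat.), t-BuOOH, salicylic acid (cat.), CH2Cl2, 0 °C → rt
Reagents that add atoms: selenium dioxide (catalytic oxygen carrier), O=[Se]=O; tert-butyl hydroperoxide (terminal oxidant), CC(C)(C)OO
Why: Catalytic SeO2 allylic oxidation (ene reaction followed by [2,3]-sigmatropic shift) of a terminal isopropylidene group is selective for the (E)-methyl group, which fixes the E trisubstituted alkene of the target; a 3-alkylfuran should tolerate these conditions.

Step 8
Reactants: 12 (2E,6S)-6-[(tert-butyldimethylsilyl)oxy]-9-(furan-3-yl)-2,6-dimethylnon-2-en-1-ol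
Product: 13 3-[(4S,7E)-9-bromo-4-[(tert-butyldimethylsilyl)oxy]-4,8-dimethylnon-7-en-1-yl]furan
Conditions: CBr4, PPh3, CH2Cl2, 0 °C
Reagents that add atoms: carbon tetrabromide, BrC(Br)(Br)Br
Why: The Appel reaction should convert the primary allylic alcohol into the primary allylic bromide at low temperature without allylic transposition or loss of alkene geometry.

Step 9
Reactants: 13 3-[(4S,7E)-9-bromo-4-[(tert-butyldimethylsilyl)oxy]-4,8-dimethylnon-7-en-1-yl]furan
Product: 14 tert-butyl{[(4S,7E)-1-(furan-3-yl)-4,8-dimethylundeca-7,10-dien-4-yl]oxy}dimethylsilane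
Conditions: tributyl(vinyl)stannane, Pd2(dba)3 (cat.), AsPh3, THF, 50 °C
Reagents that add atoms: tributyl(vinyl)stannane, C=C[Sn](CCCC)(CCCC)CCCC
Why: Stille coupling of the primary allylic bromide with the vinylstannane should join the vinyl group at the less substituted allyl terminus with retention of the E geometry, giving the skipped diene.

Step 10
Reactants: 14 tert-butyl{[(4S,7E)-1-(furan-3-yl)-4,8-dimethylundeca-7,10-dien-4-yl]oxy}dimethylsilane
Product: 15 2-[(4E,8S)-8-[(tert-butyldimethylsilyl)oxy]-11-(furan-3-yl)-4,8-dimethylundec-4-en-1-yl]-4,4,5,5-tetramethyl-1,3,2-dioxaborolane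
Conditions: HBpin, [Ir(cod)Cl]2 (cat.), dppm, CH2Cl2, rt
Reagents that add atoms: pinacolborane, CC1(C)OBOC1(C)C
Why: Iridium-catalysed hydroboration with pinacolborane is selective for the terminal alkene and gives the linear primary boronic ester; the trisubstituted alkene and the furan should not react at room temperature.

Step 11
Reactants: 15 2-[(4E,8S)-8-[(tert-butyldimethylsilyl)oxy]-11-(furan-3-yl)-4,8-dimethylundec-4-en-1-yl]-4,4,5,5-tetramethyl-1,3,2-dioxaborolane; 16 ethyl 2,4,6-tri(propan-2-yl)benzoate
Product: 19 2-[(2S,6E,10S)-10-[(tert-butyldimethylsilyl)oxy]-13-(furan-3-yl)-6,10-dimethyltridec-6-en-2-yl]-4,4,5,5-tetramethyl-1,3,2-dioxaborolane, via lithiated benzoate 17 (not isolated), via boronate complex 18 (not isolated)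
Conditions: 16, s-BuLi, (+)-sparteine, Et2O, −78 °C; then 15, −78 °C → 35 °C
Reagents that add atoms: none
Why: Lithiation–borylation: sparteine-mediated enantioselective deprotonation of 16 gives the configurationally stable (R)-α-lithio ester 17, which is borylated by 15 with retention to give 18, and the primary alkyl group then migrates from boron to carbon with inversion and loss of the benzoate (1,2-metallate rearrangement), so that C2′ is set as S under reagent control by (+)-sparteine.

Step 12
Reactants: 19 2-[(2S,6E,10S)-10-[(tert-butyldimethylsilyl)oxy]-13-(furan-3-yl)-6,10-dimethyltridec-6-en-2-yl]-4,4,5,5-tetramethyl-1,3,2-dioxaborolane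
Product: 20 potassium [(2S,6E,10S)-10-[(tert-butyldimethylsilyl)oxy]-13-(furan-3-yl)-6,10-dimethyltridec-6-en-2-yl]trifluoroborate
Conditions: KHF2 (aq.), MeOH, rt
Reagents that add atoms: potassium hydrogen difluoride, [K+].[F-].F
Why: Conversion of a pinacol boronate into the potassium trifluoroborate does not touch the C–B stereocentre and gives a storable precursor of the Lewis-acidic difluoroborane; the hindered tertiary TBS ether should survive the brief exposure.

Step 13
Reactants: 20 potassium [(2S,6E,10S)-10-[(tert-butyldimethylsilyl)oxy]-13-(furan-3-yl)-6,10-dimethyltridec-6-en-2-yl]trifluoroborate; 6 methyl (2E)-5-diazo-3-methoxy-2-methyl-4-oxopent-2-enoate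
Product: 23 (5Z)-5-[(2S,6E,10S)-10-[(tert-butyldimethylsilyl)oxy]-13-(furan-3-yl)-2,6,10-trimethyltridec-6-en-1-ylidene]-4-methoxy-3-methylfuran-2(5H)-one, via sec-alkyldifluoroborane 21 (not isolated), via difluoroboron enolate 22 (not isolated)
Conditions: Me3SiCl (1.05 equiv), MeCN/CH2Cl2, 0 °C; then 6, −40 °C → rt; then 40 °C
Reagents that add atoms: none
Why: Proposed new method: Me3SiCl strips fluoride from 20 to give the Lewis-acidic sec-alkyldifluoroborane 21, which adds to the nucleophilic diazo carbon C1′ of 6; the borate then loses N2 while the sec-alkyl group shifts from boron to C1′ with retention at C2′ (this is the C1′–C2′ bond), and the α-boryl ketone relaxes by 1,3-boron shift to the C5–O difluoroboron enolate 22. The closest known reaction type is the Hooz reaction (alkyldihaloboranes and trialkylboranes with α-diazo ketones, 1,2-shift with N2 loss to give enol borinates that are trapped by electrophiles), extended here by an intramolecular O-acylation that has its analogy in the enol-lactonisation of (Z)-4-oxoalk-2-enoic acid derivatives to 5-ylidenebutenolides. The butenolide ring closes by 5-exo-trig attack of the enolate oxygen (future O1) on the ester carbonyl C2, which the cis C3=C4 bond holds within reach, and boron leaves with the methoxide as MeOBF2, which removes the nucleophile that could reopen the enol lactone. No new stereocentre arises: C2′ is carried over from 19 because the 1,2-shift is stereoretentive at the migrating carbon, and nothing basic enough to epimerise this γ-position is present. The step needs migration of carbon only (the BF2 group offers a single carbon substituent), an enolate oxygen on C5 only (fixed by the place of the diazo group), and Z geometry at C5=C1′, which is expected because the C-bound and O-bound boron tautomers interconvert and the isomer with the alkyl group anti to the C4–OMe group (allylic 1,3-strain) is favoured in both the enolate and the lactone.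

Step 14
Reactants: 23 (5Z)-5-[(2S,6E,10S)-10-[(tert-butyldimethylsilyl)oxy]-13-(furan-3-yl)-2,6,10-trimethyltridec-6-en-1-ylidene]-4-methoxy-3-methylfuran-2(5H)-one
Product: 24 (5Z)-5-[(2S,6E,10S)-10-[(tert-butyldimethylsilyl)oxy]-13-(furan-3-yl)-2,6,10-trimethyltridec-6-en-1-ylidene]-4-hydroxy-3-methylfuran-2(5H)-one
Conditions: n-PrSLi (from n-PrSH and n-BuLi), HMPA, rt; then HCl (aq.)
Reagents that add atoms: none
Why: SN2 demethylation of the vinylogous methyl ester (methyl tetronate) by a soft thiolate in a dipolar aprotic solvent is the usual way to unmask 5-ylidene tetronic acids and should leave the ylidene geometry, the adjacent stereocentre, the furan and the silyl ether untouched.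

Step 15
Reactants: 24 (5Z)-5-[(2S,6E,10S)-10-[(tert-butyldimethylsilyl)oxy]-13-(furan-3-yl)-2,6,10-trimethyltridec-6-en-1-ylidene]-4-hydroxy-3-methylfuran-2(5H)-one
Product: 25 (5Z)-5-[(2S,6E,10S)-13-(furan-3-yl)-10-hydroxy-2,6,10-trimethyltridec-6-en-1-ylidene]-4-hydroxy-3-methylfuran-2(5H)-one (CNP0217216.2)
Conditions: HF·pyridine, pyridine, THF, 0 °C → rt
Reagents that add atoms: none
Why: Fluoride-mediated cleavage of the tertiary silyl ether with pyridine-buffered HF should release the tertiary alcohol without acid damage to the furan or isomerisation of the ylidene tetronic acid.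

## Compound list

1 | diethyl 2-methyl-3-oxobutanedioate (diethyl oxalpropionate) | CCOC(=O)C(C)C(=O)C(=O)OCC | starting material
2 | diethyl 2-methoxy-3-methylbut-2-enedioate (E/Z mixture) | CCOC(=O)C(C)=C(OC)C(=O)OCC | intermediate
3 | 2-methoxy-3-methylbut-2-enedioic acid (E/Z mixture) | COC(C(=O)O)=C(C)C(=O)O | intermediate
4 | 3-methoxy-4-methylfuran-2,5-dione | COC1=C(C)C(=O)OC1=O | intermediate
5 | (2E)-5-diazo-3-methoxy-2-methyl-4-oxopent-2-enoic acid | OC(=O)/C(C)=C(OC)\C(=O)C=[N+]=[N-] | intermediate
6 | methyl (2E)-5-diazo-3-methoxy-2-methyl-4-oxopent-2-enoate | COC(=O)/C(C)=C(OC)\C(=O)C=[N+]=[N-] | intermediate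
7 | (R)-(−)-linalool, (3R)-3,7-dimethylocta-1,6-dien-3-ol | CC(C)=CCC[C@@](C)(O)C=C | starting material
8 | tert-butyl{[(3R)-3,7-dimethylocta-1,6-dien-3-yl]oxy}dimethylsilane | CC(C)=CCC[C@@](C)(O[Si](C)(C)C(C)(C)C)C=C | intermediate
9 | 3-(bromomethyl)furan | BrCc1ccoc1 | starting material
10 | 9-[(3S)-3-[(tert-butyldimethylsilyl)oxy]-3,7-dimethyloct-6-en-1-yl]-9-borabicyclo[3.3.1]nonane | CC(C)=CCC[C@@](C)(O[Si](C)(C)C(C)(C)C)CCB1C2CCCC1CCC2 | intermediate
11 | tert-butyl{[(4S)-1-(furan-3-yl)-4,8-dimethylnon-7-en-4-yl]oxy}dimethylsilane | CC(C)=CCC[C@@](C)(O[Si](C)(C)C(C)(C)C)CCCc1ccoc1 | intermediate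
12 | (2E,6S)-6-[(tert-butyldimethylsilyl)oxy]-9-(furan-3-yl)-2,6-dimethylnon-2-en-1-ol | OC/C(C)=C/CC[C@@](C)(O[Si](C)(C)C(C)(C)C)CCCc1ccoc1 | intermediate
13 | 3-[(4S,7E)-9-bromo-4-[(tert-butyldimethylsilyl)oxy]-4,8-dimethylnon-7-en-1-yl]furan | BrC/C(C)=C/CC[C@@](C)(O[Si](C)(C)C(C)(C)C)CCCc1ccoc1 | intermediate
14 | tert-butyl{[(4S,7E)-1-(furan-3-yl)-4,8-dimethylundeca-7,10-dien-4-yl]oxy}dimethylsilane | C=CC/C(C)=C/CC[C@@](C)(O[Si](C)(C)C(C)(C)C)CCCc1ccoc1 | intermediate
15 | 2-[(4E,8S)-8-[(tert-butyldimethylsilyl)oxy]-11-(furan-3-yl)-4,8-dimethylundec-4-en-1-yl]-4,4,5,5-tetramethyl-1,3,2-dioxaborolane | CC1(C)OB(OC1(C)C)CCC/C(C)=C/CC[C@@](C)(O[Si](C)(C)C(C)(C)C)CCCc1ccoc1 | intermediate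
16 | ethyl 2,4,6-tri(propan-2-yl)benzoate | CCOC(=O)c1c(C(C)C)cc(C(C)C)cc1C(C)C | starting material
17 | (1R)-1-lithioethyl 2,4,6-tri(propan-2-yl)benzoate (sparteine complex) | [Li][C@H](C)OC(=O)c1c(C(C)C)cc(C(C)C)cc1C(C)C | intermediate
18 | lithium [(1R)-1-{[2,4,6-tri(propan-2-yl)benzoyl]oxy}ethyl][(4E,8S)-8-[(tert-butyldimethylsilyl)oxy]-11-(furan-3-yl)-4,8-dimethylundec-4-en-1-yl](pinacolato)borate | [Li+].CC(C)c1cc(C(C)C)c(C(=O)O[C@@H](C)[B-]2(CCC/C(C)=C/CC[C@@](C)(O[Si](C)(C)C(C)(C)C)CCCc3ccoc3)OC(C)(C)C(C)(C)O2)c(C(C)C)c1 | intermediate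
19 | 2-[(2S,6E,10S)-10-[(tert-butyldimethylsilyl)oxy]-13-(furan-3-yl)-6,10-dimethyltridec-6-en-2-yl]-4,4,5,5-tetramethyl-1,3,2-dioxaborolane | CC1(C)OB(OC1(C)C)[C@@H](C)CCC/C(C)=C/CC[C@@](C)(O[Si](C)(C)C(C)(C)C)CCCc1ccoc1 | intermediate
20 | potassium [(2S,6E,10S)-10-[(tert-butyldimethylsilyl)oxy]-13-(furan-3-yl)-6,10-dimethyltridec-6-en-2-yl]trifluoroborate | [K+].F[B-](F)(F)[C@@H](C)CCC/C(C)=C/CC[C@@](C)(O[Si](C)(C)C(C)(C)C)CCCc1ccoc1 | intermediate
21 | [(2S,6E,10S)-10-[(tert-butyldimethylsilyl)oxy]-13-(furan-3-yl)-6,10-dimethyltridec-6-en-2-yl]difluoroborane | FB(F)[C@@H](C)CCC/C(C)=C/CC[C@@](C)(O[Si](C)(C)C(C)(C)C)CCCc1ccoc1 | intermediate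
22 | methyl (2E,4Z,6S,10E,14S)-14-[(tert-butyldimethylsilyl)oxy]-4-[(difluoroboranyl)oxy]-17-(furan-3-yl)-3-methoxy-2,6,10,14-tetramethylheptadeca-2,4,10-trienoate | COC(=O)/C(C)=C(OC)\C(OB(F)F)=C\[C@@H](C)CCC/C(C)=C/CC[C@@](C)(O[Si](C)(C)C(C)(C)C)CCCc1ccoc1 | intermediate
23 | (5Z)-5-[(2S,6E,10S)-10-[(tert-butyldimethylsilyl)oxy]-13-(furan-3-yl)-2,6,10-trimethyltridec-6-en-1-ylidene]-4-methoxy-3-methylfuran-2(5H)-one | CC1=C(OC)/C(=C/[C@@H](C)CCC/C(C)=C/CC[C@@](C)(O[Si](C)(C)C(C)(C)C)CCCc2ccoc2)OC1=O | intermediate
24 | (5Z)-5-[(2S,6E,10S)-10-[(tert-butyldimethylsilyl)oxy]-13-(furan-3-yl)-2,6,10-trimethyltridec-6-en-1-ylidene]-4-hydroxy-3-methylfuran-2(5H)-one | CC1=C(O)/C(=C/[C@@H](C)CCC/C(C)=C/CC[C@@](C)(O[Si](C)(C)C(C)(C)C)CCCc2ccoc2)OC1=O | intermediate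
25 | (5Z)-5-[(2S,6E,10S)-13-(furan-3-yl)-10-hydroxy-2,6,10-trimethyltridec-6-en-1-ylidene]-4-hydroxy-3-methylfuran-2(5H)-one (CNP0217216.2) | CC1=C(O)/C(=C/[C@@H](C)CCC/C(C)=C/CC[C@@](C)(O)CCCc2ccoc2)OC1=O | target

## Step count and risks

Total steps: 15. Longest linear sequence: 11 steps (steps 5 to 15, from 7).

Steps most likely to fail:

1. Step 13 (proposed new method). The difluoroborane may be too weak a Lewis acid to engage the acyl-stabilised diazo carbon, the diazo ketone may lose nitrogen under the Lewis-acidic conditions without forming the C–C bond, the sequence may stop at the open keto ester without ring closure, or the geometry at C5=C1′ may be poorly controlled. The fallback uses known chemistry, sets out from 19 and comes back at 23. Matteson homologation of 19 with LiCH2Cl (BrCH2Cl, n-BuLi, THF, −78 °C → rt) would make the C1′–C2′ bond with retention and give the homologated primary pinacol boronate F1. Oxidation (NaBO3·4H2O, THF/H2O) would give the primary alcohol F2, and Dess–Martin oxidation would give the α-methyl aldehyde F3, to be used at once. Aldol addition of the C5 lithium dienolate of 4-methoxy-3-methylfuran-2(5H)-one (LDA, THF, −78 °C) to F3 would give the β-hydroxy tetronate F4 as a mixture of diastereomers. Mesylation (MsCl, Et3N) followed by DBU elimination should then give the (Z)-ylidene tetronate 23.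

2. Step 4. Diazomethane may add across the C=C bond of the anhydride as a 1,3-dipole, or the ring may be opened at the wrong carbonyl. The fallback sets out from 4 and comes back at 6. Methanolysis of 4 (MeOH, reflux) would give the half ester F5, with the acid on the methyl-bearing side, and diazomethane would turn it into the cis diester F6. One equivalent of LiOH (THF/H2O, 0 °C) should hydrolyse the more electrophilic ester next to the methoxy-bearing carbon and give the regioisomeric half acid F7. Activation as the isobutyl carbonic mixed anhydride F8 (i-BuOCOCl, N-methylmorpholine, THF, −15 °C) and acylation of diazomethane would then give 6 with the acyl position fixed by the hydrolysis and not by the ring opening.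

3. Step 6. Transmetalation of the hindered B-alkyl-9-BBN adduct may be slow, so that homocoupling or decomposition of the labile furylmethyl bromide and protodeboronation take over. The fallback sets out from 8 and comes back at 11, with the polarity of the coupling reversed. Hydroboration of 8 with 9-BBN and oxidation (NaOH, H2O2) would give the primary alcohol F9, and TsCl in pyridine the tosylate F10. Copper-catalysed alkyl–alkyl coupling (Li2CuCl4 cat., THF, −20 °C) of F10 with (furan-3-ylmethyl)magnesium bromide F11, made from 9 and magnesium, should give 11.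

Further compounds

F1 | step 13 | 2-[(2R,6E,10S)-10-[(tert-butyldimethylsilyl)oxy]-13-(furan-3-yl)-2,6,10-trimethyltridec-6-en-1-yl]-4,4,5,5-tetramethyl-1,3,2-dioxaborolane | CC1(C)OB(OC1(C)C)C[C@@H](C)CCC/C(C)=C/CC[C@@](C)(O[Si](C)(C)C(C)(C)C)CCCc1ccoc1
F2 | step 13 | (2S,6E,10S)-10-[(tert-butyldimethylsilyl)oxy]-13-(furan-3-yl)-2,6,10-trimethyltridec-6-en-1-ol | OC[C@@H](C)CCC/C(C)=C/CC[C@@](C)(O[Si](C)(C)C(C)(C)C)CCCc1ccoc1
F3 | step 13 | (2S,6E,10S)-10-[(tert-butyldimethylsilyl)oxy]-13-(furan-3-yl)-2,6,10-trimethyltridec-6-enal | O=C[C@@H](C)CCC/C(C)=C/CC[C@@](C)(O[Si](C)(C)C(C)(C)C)CCCc1ccoc1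
F4 | step 13 | 5-[(2S,6E,10S)-10-[(tert-butyldimethylsilyl)oxy]-13-(furan-3-yl)-1-hydroxy-2,6,10-trimethyltridec-6-en-1-yl]-4-methoxy-3-methylfuran-2(5H)-one (mixture of diastereomers at C5 and C1′) | COC1=C(C)C(=O)OC1C(O)[C@@H](C)CCC/C(C)=C/CC[C@@](C)(O[Si](C)(C)C(C)(C)C)CCCc1ccoc1
F5 | step 4 | (2E)-3,4-dimethoxy-2-methyl-4-oxobut-2-enoic acid | COC(=O)/C(OC)=C(C)\C(=O)O
F6 | step 4 | dimethyl (2E)-2-methoxy-3-methylbut-2-enedioate | COC(=O)/C(OC)=C(C)\C(=O)OC
F7 | step 4 | (2E)-2,4-dimethoxy-3-methyl-4-oxobut-2-enoic acid | OC(=O)/C(OC)=C(C)\C(=O)OC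
F8 | step 4 | isobutyl carbonic (2E)-2,4-dimethoxy-3-methyl-4-oxobut-2-enoic anhydride | CC(C)COC(=O)OC(=O)/C(OC)=C(C)\C(=O)OC
F9 | step 6 | (3R)-3-[(tert-butyldimethylsilyl)oxy]-3,7-dimethyloct-6-en-1-ol | CC(C)=CCC[C@@](C)(O[Si](C)(C)C(C)(C)C)CCO
F10 | step 6 | (3R)-3-[(tert-butyldimethylsilyl)oxy]-3,7-dimethyloct-6-en-1-yl 4-methylbenzenesulfonate | CC(C)=CCC[C@@](C)(O[Si](C)(C)C(C)(C)C)CCOS(=O)(=O)c1ccc(C)cc1
F11 | step 6 | (furan-3-ylmethyl)magnesium bromide | Br[Mg]Cc1ccoc1
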